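**Retrosynthetic overview**
1. Target 14 ⇐ bis-benzyl ether 13 (O-debenzylation). 13 ⇐ 3-aroyl-4,5-dihydrofuran 9 by conjugate reduction of the enol-ether enone, reductive removal of the auxiliary (C=O → CH2OH) and equilibration of the enolisable C-3.
2. Key disconnection of 9: the C3–C4 bond plus the C5–O bond ⇒ aroylacetaldehyde salt 7 and cinnamoyl sultam 5. C3 and C4 are the two α-carbons of a 1,4-dicarbonyl array, both natural donor positions. The dicarbonyl α-carbon is made to react with reversed polarity, as an electrophilic radical generated with Mn(OAc)3 (a one-electron enolonium equivalent).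
3. Ring order: the only ring (the oxolane) is closed in that same step, as a 4,5-dihydrofuran. C-4 and C-5 are set there (auxiliary control, trans closure); C-3 is set last under thermodynamic control.
4. 5 ⇐ aldehyde 1 + malonic acid + sultam 3. 7 ⇐ acetophenone 6 + ethyl formate.

Assumption: the (1R)-(+)-sultam shields the C-α re face of its E-enoyl amide (mirror image of the sense I recall for the (1S)-(−)-auxiliary), so the radical adds to the si face; if the sense proved opposite, the (1S)-(−)-sultam would be used with no other change; ketone 6 is taken as a catalogue item.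

Ring numbering used below: O1, C2, C3 (aroyl), C4 (CH2OH or acyl), C5 (aryl).

**Step 1**
Reactants: 1 3-(benzyloxy)-4-methoxybenzaldehyde
Product: 2 (E)-3-[3-(benzyloxy)-4-methoxyphenyl]prop-2-enoic acid
Conditions: malonic acid (1.5 equiv), pyridine, piperidine (cat.), 90 °C
Reagents that add atoms: malonic acid, OC(=O)CC(=O)O
Why: Knoevenagel–Doebner condensation with in-situ decarboxylation gives only the E acid from an electron-rich benzaldehyde; no stereocentre is formed.

**Step 2**
Reactants: 2 (E)-3-[3-(benzyloxy)-4-methoxyphenyl]prop-2-enoic acid; 3 (1R)-(+)-2,10-camphorsultam (3aR,6S,7aS)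
Product: 5 N-{(E)-3-[3-(benzyloxy)-4-methoxyphenyl]prop-2-enoyl}-(1R)-(+)-2,10-camphorsultam, via acid chloride 4 (not isolated)
Conditions: (COCl)2, DMF (cat.), CH2Cl2, 0 °C → rt; then 3, NaH, toluene, 0 °C → rt
Reagents that add atoms: none
Why: N-acylation of the sodium salt of the sultam by the acid chloride (standard auxiliary attachment) leaves the E alkene untouched and places the chiral controller next to the carbon that becomes C-4.

**Step 3**
Reactants: 6 1-[3-(benzyloxy)-4-methoxyphenyl]ethan-1-one
Product: 7 sodium (Z)-3-[3-(benzyloxy)-4-methoxyphenyl]-3-oxoprop-1-en-1-olate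
Conditions: NaH, HCO2Et, THF/Et2O, 0 °C → rt; salt filtered off
Reagents that add atoms: ethyl formate, CCOC=O; sodium hydride, [Na+].[H-]
Why: crossed Claisen condensation (formylation) of the methyl ketone enolate with the non-enolisable formate ester is driven by precipitation of the stabilised sodium enolate, which is stored and used as such.

**Step 4 (key step)**
Reactants: 5 N-{(E)-3-[3-(benzyloxy)-4-methoxyphenyl]prop-2-enoyl}-(1R)-(+)-2,10-camphorsultam; 7 sodium (Z)-3-[3-(benzyloxy)-4-methoxyphenyl]-3-oxoprop-1-en-1-olate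
Product: 9 N-acyl (1R)-(+)-2,10-camphorsultam of (4S,5S)-3-[3-(benzyloxy)-4-methoxybenzoyl]-5-[3-(benzyloxy)-4-methoxyphenyl]-4,5-dihydrofuran-4-carboxylic acid (4,5-trans), via hydroxymethylene ketone 8 (not isolated)
Conditions: Mn(OAc)3·2H2O (2.5 equiv), AcOH, 45 °C, N2; 7 (1.5 equiv) added over 2 h
Reagents that add atoms: none
Why: manganese triacetate oxidative radical annulation of a 1,3-dicarbonyl compound with an alkene (dihydrofuran synthesis): one-electron oxidation of the trivalent manganese enolate of 8 makes the dicarbonyl α-carbon an electrophilic radical that adds to C-α of 5 on the si face left open by the sultam (sets C-4), and the resulting p-alkoxybenzylic radical is oxidised to the cation, which is closed by the hydroxymethylene oxygen anti to the C-4 substituent (sets C-5, trans).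

**Step 5**
Reactants: 9 N-acyl sultam of the (4S,5S)-dihydrofuran-4-carboxylic acid
Product: 13 [(3S,4R,5S)-5-[3-(benzyloxy)-4-methoxyphenyl]-4-(hydroxymethyl)oxolan-3-yl][3-(benzyloxy)-4-methoxyphenyl]methanone, via lithium enolate 10 (not isolated), via enolate alkoxide 11 (not isolated), via cis ketone 12 (not isolated)
Conditions: LiBH(s-Bu)3 (1.1 equiv), THF, −78 °C; then LiAlH4 (1.5 equiv), −78 → 0 °C; EtOAc, then MeOH, rt, 3 h; aq. potassium sodium tartrate
Reagents that add atoms: none
Why: 1,4-hydride reduction of the β-alkoxy enone by the bulky borohydride (the isoflavone-to-isoflavanone reaction type) gives enolate 10, which masks the ketone while LiAlH4 performs the standard reductive cleavage of the N-acyl sultam to the primary alcohol, and the methoxide formed on quench epimerises the enolisable C-3 through 12 to the more stable all-trans ketone, C-4 and C-5 being untouched.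

**Step 6**
Reactants: 13 [(3S,4R,5S)-5-[3-(benzyloxy)-4-methoxyphenyl]-4-(hydroxymethyl)oxolan-3-yl][3-(benzyloxy)-4-methoxyphenyl]methanone
Product: 14 [(3S,4R,5S)-5-(3-hydroxy-4-methoxyphenyl)-4-(hydroxymethyl)oxolan-3-yl](3-hydroxy-4-methoxyphenyl)methanone
Conditions: H2 (1 atm), Pd/C (10 wt%), EtOAc, rt, stopped at full conversion
Reagents that add atoms: none
Why: catalytic hydrogenolysis cleaves the two aryl benzyl ethers faster than the cyclic dialkyl benzylic ether or the aryl ketone under neutral conditions at 1 atm, and no stereocentre is affected.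

**Compound list**
1 | 3-(benzyloxy)-4-methoxybenzaldehyde | COc1ccc(C=O)cc1OCc1ccccc1 | starting material
2 | (E)-3-[3-(benzyloxy)-4-methoxyphenyl]prop-2-enoic acid | COc1ccc(/C=C/C(=O)O)cc1OCc1ccccc1 | intermediate
3 | (1R)-(+)-2,10-camphorsultam; (3aR,6S,7aS)-8,8-dimethylhexahydro-3H-3a,6-methano-2,1-benzisothiazole 2,2-dioxide | O=S1(=O)C[C@@]23CC[C@@H](C[C@@H]2N1)C3(C)C | starting material
4 | (E)-3-[3-(benzyloxy)-4-methoxyphenyl]prop-2-enoyl chloride | COc1ccc(/C=C/C(Cl)=O)cc1OCc1ccccc1 | intermediate
5 | N-{(E)-3-[3-(benzyloxy)-4-methoxyphenyl]prop-2-enoyl}-(1R)-(+)-2,10-camphorsultam | O=S1(=O)C[C@@]23CC[C@@H](C[C@@H]2N1C(=O)/C=C/c1ccc(OC)c(OCc4ccccc4)c1)C3(C)C | intermediate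
6 | 1-[3-(benzyloxy)-4-methoxyphenyl]ethan-1-one | COc1ccc(C(C)=O)cc1OCc1ccccc1 | starting material
7 | sodium (Z)-3-[3-(benzyloxy)-4-methoxyphenyl]-3-oxoprop-1-en-1-olate | [Na+].[O-]/C=C\C(=O)c1ccc(OC)c(OCc2ccccc2)c1 | intermediate
8 | (Z)-1-[3-(benzyloxy)-4-methoxyphenyl]-3-hydroxyprop-2-en-1-one (enol form of the 3-oxopropanal) | O/C=C\C(=O)c1ccc(OC)c(OCc2ccccc2)c1 | intermediate
9 | N-acyl (1R)-(+)-2,10-camphorsultam of (4S,5S)-3-[3-(benzyloxy)-4-methoxybenzoyl]-5-[3-(benzyloxy)-4-methoxyphenyl]-4,5-dihydrofuran-4-carboxylic acid | O=S1(=O)C[C@@]23CC[C@@H](C[C@@H]2N1C(=O)[C@@H]1[C@@H](c4ccc(OC)c(OCc5ccccc5)c4)OC=C1C(=O)c1ccc(OC)c(OCc4ccccc4)c1)C3(C)C | intermediate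
10 | lithium enolate of the (4S,5S)-3-aroyl-5-aryl-oxolane-4-carbonyl sultam (exocyclic C3=C(OLi)Ar) | [Li+].O=S1(=O)C[C@@]23CC[C@@H](C[C@@H]2N1C(=O)[C@@H]1[C@@H](c4ccc(OC)c(OCc5ccccc5)c4)OCC1=C([O-])c1ccc(OC)c(OCc4ccccc4)c1)C3(C)C | intermediate
11 | dilithium enolate alkoxide of the (4R,5S)-4-(oxidomethyl)-5-aryl-oxolan-3-ylidene aryl methanolate | [Li+].[Li+].[O-]C[C@@H]1[C@@H](c2ccc(OC)c(OCc3ccccc3)c2)OCC1=C([O-])c1ccc(OC)c(OCc2ccccc2)c1 | intermediate
12 | [(3R,4R,5S)-5-[3-(benzyloxy)-4-methoxyphenyl]-4-(hydroxymethyl)oxolan-3-yl][3-(benzyloxy)-4-methoxyphenyl]methanone (3,4-cis epimer of 13) | COc1ccc(C(=O)[C@H]2CO[C@H](c3ccc(OC)c(OCc4ccccc4)c3)[C@H]2CO)cc1OCc1ccccc1 | intermediate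
13 | [(3S,4R,5S)-5-[3-(benzyloxy)-4-methoxyphenyl]-4-(hydroxymethyl)oxolan-3-yl][3-(benzyloxy)-4-methoxyphenyl]methanone (all-trans) | COc1ccc(C(=O)[C@@H]2CO[C@H](c3ccc(OC)c(OCc4ccccc4)c3)[C@H]2CO)cc1OCc1ccccc1 | intermediate
14 | [(3S,4R,5S)-5-(3-hydroxy-4-methoxyphenyl)-4-(hydroxymethyl)oxolan-3-yl](3-hydroxy-4-methoxyphenyl)methanone | COc1ccc(C(=O)[C@@H]2CO[C@H](c3ccc(OC)c(O)c3)[C@H]2CO)cc1O | target

**Step count**
Total: 6 steps. Longest linear sequence: 5 steps (steps 1, 2, 4, 5, 6); step 3 is the one-step side branch.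

**Three steps most likely to fail, with fallbacks**

Step 4. Three things can go wrong. The cation may be closed by the aryl-ketone oxygen instead of the hydroxymethylene oxygen, giving the 2-aryl-3-formyl isomer. Compound 8 may self-condense to the 1,3,5-triaroylbenzene in warm acetic acid. The facial selectivity of the sultam may be only moderate. The fallback sets out from 5 and comes back at 9. Compound 5 is annulated under the same Mn(OAc)3/AcOH conditions with commercial sodium malonaldehyde, a symmetrical dicarbonyl that can close in only one way and does not trimerise to an aroylbenzene, to give the 3-formyl dihydrofuran F1. The aryl Grignard reagent F2, made from commercial 2-(benzyloxy)-4-bromo-1-methoxybenzene and Mg in THF, is added to the aldehyde of F1 at −78 °C (the N-acyl sultam is far less reactive) to give the carbinol F3 as an epimer mixture. MnO2 in CH2Cl2 oxidises this allylic, benzylic alcohol to 9. The aryl–carbonyl bond is thus made by a polar addition after the annulation instead of being carried through it.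

Step 5. The bulky borohydride might attack in a 1,2 sense or react sluggishly with the doubly deactivated enone. Enolate 10 might not survive the LiAlH4 stage (ring opening by β-alkoxide loss, or acylation). Over-reduction of the ketone on quench is also possible. The fallback sets out from 9 and comes back at 13, with the three operations done separately and without a strong hydride near the ketone. LiOH/H2O2 in THF/H2O at 0 °C removes the auxiliary hydrolytically to give the carboxylic acid F4. BH3·SMe2 in THF at 0 °C reduces the acid chemoselectively to the alcohol F5, leaving the vinylogous ester intact. F5 is then reduced with LiBH(s-Bu)3 (2.2 equiv, THF, −78 °C; passing through 11 and 12) and equilibrated with K2CO3 in MeOH to 13.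

Step 6. Pd/C and H2 may also cleave the benzylic C5–O bond of the oxolane (a p-alkoxybenzylic ether) or reduce the aryl ketone. The fallback sets out from 13 and comes back at 14. Hydrogenolysis is replaced by Lewis-acid dealkylation with BCl3 and pentamethylbenzene as benzyl-cation scavenger in CH2Cl2 at −78 °C. This removes aryl benzyl ethers in preference to aryl methyl ethers and involves no reducing agent; no new intermediate is formed.

**Further compounds**
F1 | step 4 | N-acyl (1R)-(+)-2,10-camphorsultam of (4S,5S)-5-[3-(benzyloxy)-4-methoxyphenyl]-3-formyl-4,5-dihydrofuran-4-carboxylic acid | O=S1(=O)C[C@@]23CC[C@@H](C[C@@H]2N1C(=O)[C@@H]1[C@@H](c4ccc(OC)c(OCc5ccccc5)c4)OC=C1C=O)C3(C)C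
F2 | step 4 | [3-(benzyloxy)-4-methoxyphenyl]magnesium bromide | COc1ccc([Mg]Br)cc1OCc1ccccc1
F3 | step 4 | N-acyl (1R)-(+)-2,10-camphorsultam of (4S,5S)-5-[3-(benzyloxy)-4-methoxyphenyl]-3-{[3-(benzyloxy)-4-methoxyphenyl](hydroxy)methyl}-4,5-dihydrofuran-4-carboxylic acid (carbinol epimers) | O=S1(=O)C[C@@]23CC[C@@H](C[C@@H]2N1C(=O)[C@@H]1[C@@H](c4ccc(OC)c(OCc5ccccc5)c4)OC=C1C(O)c1ccc(OC)c(OCc4ccccc4)c1)C3(C)C
F4 | step 5 | (4S,5S)-3-[3-(benzyloxy)-4-methoxybenzoyl]-5-[3-(benzyloxy)-4-methoxyphenyl]-4,5-dihydrofuran-4-carboxylic acid | COc1ccc(C(=O)C2=CO[C@H](c3ccc(OC)c(OCc4ccccc4)c3)[C@H]2C(=O)O)cc1OCc1ccccc1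
F5 | step 5 | [(4R,5S)-5-[3-(benzyloxy)-4-methoxyphenyl]-4-(hydroxymethyl)-4,5-dihydrofuran-3-yl][3-(benzyloxy)-4-methoxyphenyl]methanone | COc1ccc(C(=O)C2=CO[C@H](c3ccc(OC)c(OCc4ccccc4)c3)[C@H]2CO)cc1OCc1ccccc1
F0 | step 6 | none | none
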